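(Its constants belong to no real substance, and the outcome is calculated.)

**Two roads.** Target and side product both need the second intermediate, J: J meets the open intermediate on one road and the substrate on the other. Since J stands in both rates, it cancels from their ratio once substrate and open intermediate hold their equilibrium. That ratio of rates, target over side product, is then s, the selectivity factor: the target step's constant times the opening equilibrium constant, over the side-product step's constant. J comes from the partner; the substrate opens reversibly.

| setting | east | south-east | north | south |
|---|---|---|---|---|
| substrate | 2.1 M | 2.1 M | 2.1 M | 2.1 M |
| partner | 1.20 equiv | 1.20 equiv | 1.20 equiv | 1.20 equiv |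
| temperature | 25 °C | 75 °C | 0 °C | 50 °C |
| time | 10 h | 10 h | 10 h | 10 h |

1. the flask with the highest amount of target, in percent of the substrate charged ("all alike" if they lie within 1.5 percentage points) (east / south-east / north / south / all alike)
2. final target, as a percentage of the substrate charged, in east
3. final target, as a percentage of the substrate charged, in south-east
4. final target, as a percentage of the substrate charged, in north
5. final target, as a percentage of the substrate charged, in south

- the list of constants is for 25 °C, to be carried to other temperatures by the activation energies and enthalpies

    substrate ⇌ open intermediate (K1 = 0.20, k1 = 0.00376 /min, Ea1 = 106 kJ/mol, ΔH1 = −31.0 kJ/mol)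
    open intermediate + second intermediate → target (k2 = 0.00892 /M/min, Ea2 = 58.0 kJ/mol)
    partner → second intermediate (k3 = 0.00740 /min, Ea3 = 87.0 kJ/mol)
    substrate + second intermediate → side product (k4 = 0.00549 /M/min, Ea4 = 71.0 kJ/mol)
    (constants at 25 °C)

**The ladder.** We take east first. Substrate and open intermediate relax with a half-life of 0.512 h, and the partner's half-life is 1.56 h, so relaxation is quicker. Even if the whole partner charge, 2.52 M, stood as J, the substrate's half-life by the side road would be 0.835 h, still longer than the relaxation. That figure is a lower limit: with less J standing the side road is slower, so relaxation comes first and we leave the order of the side road and the partner open.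

**The ceiling.** The open intermediate falls back as fast as it goes on when J reaches J*, here 2.11 M. Any J below that still pulls the true ratio down to s/(1 + J/J*). In east s is 0.325, so target stays under 24.5%.

**Other flasks.** Heating lowers s with an energy of 44.0 kJ/mol, while J* climbs to 24.8 M in south and 205 M in south-east, above the charge. The partner's half-life in south is 0.103 h, and the partner charge exceeds the substrate's. So s gives the split directly: 0.0823 and 7.61% in south, 0.0254 and 2.48% in south-east. In north the opening constant is 7.51 × 10⁻⁵ /min, so target, which must pass through opening, stays under 4.50%. Among these figures, the best flask is east.

**The forecast.** It named east, with 18% in east, 2.5% in south-east, 0.35% in north and 7.5% in south, holding that “heating shrinks the open-intermediate share”. Our east figure is a ceiling; its figure is a value, and lies below that ceiling.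

**The result.** The best flask is east, with 18.9% in east, 2.48% in south-east, 0.300% in north and 7.54% in south.

**Reading it back.** In east at 1.53 h the open intermediate falls back 2.8 times as fast as it goes on, and target over side product at 100 h reads 0.264, lower than s. In south, where s is 0.0823, the same ratio at 10.0 h reads 0.0816.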